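**Assumption:** the target SMILES has no stereocentre, no stereogenic acyclic double bond and no configurationally stable axis (the benzofuran-2-yl–aryl bond rotates freely), so the molecule is achiral and no enantioselective step is needed.

## Retrosynthetic overview

1. Cathafuran C (16) comes from its bis-MOM ether 15 by global deprotection.
2. 15 comes from a one-pot, regioselective 2-benzofuranyl/prenyl difunctionalisation of a 7-alkoxy-2H-chromen-5,6-yne (the proposed new step). This forms the C5–benzofuran and C6–prenyl bonds together from iodo-triflate 11, benzofuran 13 and prenyl bromide 14.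
3. 11 comes from 5,7-dihydroxy-2,2-dimethylchroman-4-one (3) by 7-O-MOM protection, C6 iodination, 5-O-triflation and C4 reduction/dehydration. The phloroglucinol C5 oxygen serves as the aryne leaving group.
4. 3 comes from phloroglucinol and 3,3-dimethylacrylic acid.
5. Ring order: the pyranone ring is built first (step 1) and converted to the 2H-chromene in steps 5–6. The benzofuran ring is bought in as 6-hydroxybenzofuran, and the key step joins the two halves.

## Route

**Step 1**
Reactants: 1 phloroglucinol; 2 3,3-dimethylacrylic acid
Product: 3, 5,7-dihydroxy-2,2-dimethylchroman-4-one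
Conditions: MeSO3H/P2O5, 70 °C
Reagents that add atoms: none beyond reactants 1 and 2 (2: CC(C)=CC(=O)O)
Why: Friedel–Crafts acylation followed by intramolecular oxa-Michael addition closes the chromanone, and the symmetry of phloroglucinol allows only one regioisomer.

**Step 2**
Reactants: 3; 4 chloromethyl methyl ether (MOMCl)
Product: 5, 5-hydroxy-7-(methoxymethoxy)-2,2-dimethylchroman-4-one
Conditions: MOMCl (1.1 equiv), iPr2NEt, CH2Cl2, 0 °C → rt
Reagents that add atoms: MOMCl (4), COCCl
Why: O-alkylation (MOM protection) is selective for the 7-OH because the 5-OH is hydrogen-bonded to the C4 carbonyl and is much less nucleophilic.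

**Step 3**
Reactants: 5; 6 benzyltrimethylammonium dichloroiodate
Product: 7, 5-hydroxy-6-iodo-7-(methoxymethoxy)-2,2-dimethylchroman-4-one
Conditions: BnMe3N·ICl2 (1.05 equiv), CaCO3, CH2Cl2/MeOH, rt
Reagents that add atoms: benzyltrimethylammonium dichloroiodate (6), C[N+](C)(C)Cc1ccccc1.Cl[I-]Cl
Why: Electrophilic aromatic iodination under acid-scavenged conditions goes ortho to the chelated 5-OH (C6), the selectivity expected for 5-hydroxy-7-alkoxy benzopyranones with this reagent.

**Step 4**
Reactants: 7; 8 triflic anhydride
Product: 9, 6-iodo-7-(methoxymethoxy)-2,2-dimethyl-4-oxochroman-5-yl trifluoromethanesulfonate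
Conditions: Tf2O, pyridine, CH2Cl2, 0 °C → rt
Reagents that add atoms: Tf2O (8), O=S(=O)(OS(=O)(=O)C(F)(F)F)C(F)(F)F
Why: O-sulfonylation of the phenol turns the C5 oxygen into the leaving group for aryne generation, and pyridine buffers the MOM ether.

**Step 5**
Reactants: 9
Product: 10, (±)-4-hydroxy-6-iodo-7-(methoxymethoxy)-2,2-dimethylchroman-5-yl trifluoromethanesulfonate
Conditions: DIBAL-H, CH2Cl2, −78 °C
Reagents that add atoms: none
Why: 1,2-hydride reduction of the aryl ketone at low temperature leaves the triflate, iodide and MOM untouched; the racemic C4 carbinol is removed in the next step.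

**Step 6**
Reactants: 10
Product: 11, 6-iodo-7-(methoxymethoxy)-2,2-dimethyl-2H-chromen-5-yl trifluoromethanesulfonate
Conditions: MsCl, Et3N, CH2Cl2, 0 °C → rt; then DBU, 40 °C
Reagents that add atoms: none
Why: Mesylation and base-mediated elimination (dehydration) of the benzylic alcohol gives the 2H-chromene C3=C4 bond without acid, so MOM, triflate and iodide survive.

**Step 7**
Reactants: 12 6-hydroxybenzofuran; 4 MOMCl
Product: 13, 6-(methoxymethoxy)benzofuran
Conditions: NaH, DMF, 0 °C; MOMCl, 0 °C → rt
Reagents that add atoms: MOMCl (4), COCCl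
Why: Williamson-type O-alkylation (MOM protection) of the phenoxide.

**Step 8 (key step)**
Reactants: 11; 13; 14 prenyl bromide
Product: 15, 6-(methoxymethoxy)-2-[7-(methoxymethoxy)-2,2-dimethyl-6-(3-methylbut-2-en-1-yl)-2H-chromen-5-yl]benzofuran
Conditions: 13 (3 equiv), n-BuLi, THF, −78 °C; MgBr2·OEt2; add 11, then Me3SiCH2MgCl (1.2 equiv), −78 → −20 °C; CuBr·SMe2, then prenyl bromide (excess), −20 → 0 °C
Reagents that add atoms: prenyl bromide (14), CC(C)=CCBr
Why: Proposed new method: I/Mg exchange at C6 of 11 and β-elimination of triflate generate a 7-(methoxymethoxy)-2,2-dimethyl-2H-chromen-5,6-yne, an aryne class not previously used; the inductively withdrawing C7–O group distorts the aryne so the 2-benzofuranyl Grignard adds at the distal carbon C5, leaving a MOM-chelated C6 arylmagnesium that, after Mg→Cu transmetalation, is allylated by prenyl bromide at its CH2 terminus (SN2; the γ-carbon is tertiary and the arylcopper is di-ortho-substituted), so the biaryl and C6–prenyl bonds form regiospecifically in one pot; the closest known reaction type is addition of aryl Grignard reagents to arynes generated from 2-iodoaryl sulfonates/triflates with electrophilic trapping of the resulting 2-biarylmagnesium, combined with copper-mediated prenylation of ortho-alkoxy aryl metals.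

**Step 9**
Reactants: 15
Product: 16, cathafuran C
Conditions: TMSOTf, 2,2′-bipyridyl, CH2Cl2, 0 °C → rt; then H2O
Reagents that add atoms: none
Why: Silyl-triflate/bipyridyl cleavage of the two aryl MOM ethers via aryl TMS ethers, then hydrolysis, is a buffered acetal deprotection that avoids protic acid on the chromene and the ortho-prenylphenol.

## Compound list

1 | phloroglucinol (benzene-1,3,5-triol) | Oc1cc(O)cc(O)c1 | starting material
2 | 3,3-dimethylacrylic acid | CC(C)=CC(=O)O | starting material
3 | 5,7-dihydroxy-2,2-dimethylchroman-4-one | CC1(C)CC(=O)c2c(O)cc(O)cc2O1 | intermediate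
4 | chloromethyl methyl ether (MOMCl) | COCCl | starting material (reagent)
5 | 5-hydroxy-7-(methoxymethoxy)-2,2-dimethylchroman-4-one | CC1(C)CC(=O)c2c(O)cc(OCOC)cc2O1 | intermediate
6 | benzyltrimethylammonium dichloroiodate | C[N+](C)(C)Cc1ccccc1.Cl[I-]Cl | starting material (reagent)
7 | 5-hydroxy-6-iodo-7-(methoxymethoxy)-2,2-dimethylchroman-4-one | CC1(C)CC(=O)c2c(O)c(I)c(OCOC)cc2O1 | intermediate
8 | trifluoromethanesulfonic anhydride | O=S(=O)(OS(=O)(=O)C(F)(F)F)C(F)(F)F | starting material (reagent)
9 | 6-iodo-7-(methoxymethoxy)-2,2-dimethyl-4-oxochroman-5-yl trifluoromethanesulfonate | CC1(C)CC(=O)c2c(OS(=O)(=O)C(F)(F)F)c(I)c(OCOC)cc2O1 | intermediate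
10 | (±)-4-hydroxy-6-iodo-7-(methoxymethoxy)-2,2-dimethylchroman-5-yl trifluoromethanesulfonate | CC1(C)CC(O)c2c(OS(=O)(=O)C(F)(F)F)c(I)c(OCOC)cc2O1 | intermediate
11 | 6-iodo-7-(methoxymethoxy)-2,2-dimethyl-2H-chromen-5-yl trifluoromethanesulfonate | CC1(C)C=Cc2c(OS(=O)(=O)C(F)(F)F)c(I)c(OCOC)cc2O1 | intermediate
12 | 6-hydroxybenzofuran | Oc1ccc2ccoc2c1 | starting material
13 | 6-(methoxymethoxy)benzofuran | COCOc1ccc2ccoc2c1 | intermediate
14 | prenyl bromide (1-bromo-3-methylbut-2-ene) | CC(C)=CCBr | starting material
15 | 6-(methoxymethoxy)-2-[7-(methoxymethoxy)-2,2-dimethyl-6-(3-methylbut-2-en-1-yl)-2H-chromen-5-yl]benzofuran | COCOc1ccc2cc(-c3c(CC=C(C)C)c(OCOC)cc4OC(C)(C)C=Cc34)oc2c1 | intermediate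
16 | cathafuran C | CC(C)=CCc1c(O)cc2c(c1-c1cc3ccc(O)cc3o1)C=CC(C)(C)O2 | target

## Summary

Total step count: 9.
Longest linear sequence: 8 steps (steps 1–6, 8, 9 from phloroglucinol).

Three steps most likely to fail:

1. **Step 8 (proposed new aryne difunctionalisation).** Risks are wrong-site addition, protonation instead of prenylation, or aryne decomposition. Fallback with known chemistry, from the same intermediate 11: two sequential chemoselective Pd couplings.
   - First, a C–I-selective, linear-selective Negishi coupling with prenylzinc bromide (Pd/biarylphosphine catalyst).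
   - Then a Suzuki–Miyaura coupling of the hindered C5 triflate with the 2-pinacolboronate of 13 (made by n-BuLi, then iPrOBpin), using an XPhos-Pd precatalyst with K3PO4 in THF/H2O.

2. **Step 3 (C6 versus C8 iodination).** Fallback: replace electrophilic substitution with directed ortho-metalation.
   - Reduce and dehydrate 5 to the 5-hydroxychromene and convert the 5-OH to its N-isopropyl carbamate.
   - N-silylate and lithiate (TBSOTf/TMEDA, then n-BuLi) at C6, the position flanked by the carbamate and OMOM, and quench with I2.
   - Cleave the carbamate (Et2NH/DBU) and triflate (PhNTf2) to converge on 11.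

3. **Step 9 (MOM removal on an acid-sensitive chromene and ortho-prenylphenol).** Fallback: change the protecting-group strategy. Carry both phenols as TIPS ethers (TIPSCl/imidazole in steps 2 and 7) so the final step is a fluoride desilylation (TBAF/AcOH, THF, 0 °C) with no Lewis or protic acid.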